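**Retrosynthetic overview**
- The C1' carbinol comes last, by transfer hydrogenation of a 3-acetyl diketone. Before that come C-acetylation, the C6 enoate (allylic hydroxylation, then esterification) and the C1 ester (Mitsunobu inversion of a bicyclic acyloin).
- Key disconnection: the acyloin C(=O)–CH(OH) bond of the cyclopentanone. A carbene-derived acyl anion (Breslow intermediate) from one aldehyde attacks the second aldehyde of a trans-2,3-disubstituted methylidenecyclohexane dialdehyde.
- The dialdehyde comes from an enantiopure 4-isopropylcyclohexenone by anti conjugate addition of a masked acetaldehyde carbanion, α-dimethoxymethylation and methylenation while only one ketone exists.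
- The enone comes from two commodity carbonyl compounds by an organocatalytic Michael/aldol sequence.
- Ring order: cyclohexane first, cyclopentanone second (key step); side chain and esters last.

Assumption: every starting material in the compound list, the two carboxylic acids and the Grignard solution included, is taken as a catalogue chemical; ring locants follow octahydroinden-2-one numbering (C1 acyloxy carbon, C2 ketone, C3 side-chain carbon, C3a, C4 isopropyl carbon, C6 enoate carbon, C7 methylidene carbon, C7a).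

The stereochemical outcomes at C1 (step 4), C6 (step 6) and C1'/C3 (step 9) are predictions from models and analogy, not established results.

**Step 1**
Reactants: 1 3-methylbutanal; 2 but-3-en-2-one
Product: 4 (4R)-4-(propan-2-yl)cyclohex-2-en-1-one, via keto-aldehyde 3 (not isolated)
Conditions: (R)-2-[diphenyl(trimethylsilyloxy)methyl]pyrrolidine (5 mol%), ethyl 3,4-dihydroxybenzoate (20 mol%), neat, 4 °C; then LiOH (10 mol%), iPrOH, 23 °C
Reagents that add atoms: none
Why: Enamine-catalysed asymmetric Michael addition (the bulky silyloxydiphenylmethyl group shields one enamine face and fixes the isopropyl carbon as R) followed by intramolecular aldol condensation, an organocatalytic Robinson annulation.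

**Step 2**
Reactants: 4 (4R)-4-(propan-2-yl)cyclohex-2-en-1-one; 5 (1,3-dioxolan-2-ylmethyl)magnesium bromide
Product: 7 (2R,3R,4R)-2-(dimethoxymethyl)-3-(1,3-dioxolan-2-ylmethyl)-4-(propan-2-yl)cyclohexan-1-one, via silyl enol ether 6 (not isolated)
Conditions: 5 (1.5 equiv), CuBr·SMe2 (10 mol%), TMSCl, THF, −78 → −30 °C; pentane, filter, solvent switch; then HC(OMe)3, TMSOTf (10 mol%), CH2Cl2, −78 °C
Reagents that add atoms: trimethyl orthoformate COC(OC)OC; chlorotrimethylsilane C[Si](C)(C)Cl (its silicon stays only in 6)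
Why: Copper-catalysed, TMSCl-accelerated conjugate addition anti to the isopropyl group gives the regiodefined enol silane, and its Mukaiyama-type alkylation by the dimethoxycarbenium ion occurs anti to the new C3 substituent, so all three substituents are equatorial (C2 can also epimerise to this arrangement).

**Step 3**
Reactants: 7 (2R,3R,4R)-2-(dimethoxymethyl)-3-(1,3-dioxolan-2-ylmethyl)-4-(propan-2-yl)cyclohexan-1-one
Product: 8 2-{[(1R,2S,6R)-2-(dimethoxymethyl)-3-methylidene-6-(propan-2-yl)cyclohexyl]methyl}-1,3-dioxolane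
Conditions: Ph3PCH3Br, KOtBu, THF, 0 → 23 °C
Reagents that add atoms: methyltriphenylphosphonium bromide C[P+](c1ccccc1)(c1ccccc1)c1ccccc1.[Br-]
Why: Wittig methylenation of the only carbonyl group in the molecule, placed here so that no second ketone competes; the epimerisable C2 stays trans-diequatorial and ylide addition at 0 °C is expected to outrun β-methoxide loss.

**Step 4**
Reactants: 8 2-{[(1R,2S,6R)-2-(dimethoxymethyl)-3-methylidene-6-(propan-2-yl)cyclohexyl]methyl}-1,3-dioxolane
Product: 10 (1S,3aR,4R,7aS)-1-hydroxy-7-methylidene-4-(propan-2-yl)octahydro-2H-inden-2-one, via dialdehyde 9 (not isolated)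
Conditions: 2 M HCl, THF, 0 → 23 °C; extractive work-up, crude used at once; then 2-(pentafluorophenyl)-6,7-dihydro-5H-pyrrolo[2,1-c][1,2,4]triazol-2-ium tetrafluoroborate (10 mol%), iPr2NEt (10 mol%), CH2Cl2, 23 °C
Reagents that add atoms: water O
Why: Key step, an N-heterocyclic-carbene intramolecular cross-benzoin: the carbene adds to the unbranched aldehyde, and the Breslow intermediate (acyl anion equivalent) attacks the α-branched aldehyde 5-exo, joining two carbonyl carbons and closing the trans-fused cyclopentanone; attack anti to the sp2 C7 with the aldehyde oxygen turned outwards should give the equatorial (1S) carbinol, cis to H-7a.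

**Step 5**
Reactants: 10 (1S,3aR,4R,7aS)-1-hydroxy-7-methylidene-4-(propan-2-yl)octahydro-2H-inden-2-one; 11 (2R)-2-methylbutanoic acid
Product: 12 (1R,3aR,4R,7aS)-7-methylidene-2-oxo-4-(propan-2-yl)octahydro-1H-inden-1-yl (2R)-2-methylbutanoate
Conditions: 11 (1.5 equiv), PPh3, DIAD, toluene, 0 → 23 °C
Reagents that add atoms: none
Why: Mitsunobu esterification: SN2 displacement of the oxyphosphonium group at the carbonyl-activated C1 by the carboxylate inverts C1 to the axial (1R) ester, and the stereocentre of the acid is not touched.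

**Step 6**
Reactants: 12 (1R,3aR,4R,7aS)-7-methylidene-2-oxo-4-(propan-2-yl)octahydro-1H-inden-1-yl (2R)-2-methylbutanoate
Product: 13 (1R,3aR,4R,6S,7aS)-6-hydroxy-7-methylidene-2-oxo-4-(propan-2-yl)octahydro-1H-inden-1-yl (2R)-2-methylbutanoate
Conditions: SeO2 (0.3 equiv), t-BuOOH (3 equiv), CH2Cl2, 23 °C
Reagents that add atoms: tert-butyl hydroperoxide CC(C)(C)OO (terminal oxygen source); selenium dioxide O=[Se]=O (catalytic oxygen carrier)
Why: Sharpless catalytic SeO2 allylic hydroxylation (ene reaction, then 2,3-sigmatropic shift): in a 1,1-disubstituted alkene the ring CH2 (C6) reacts before the methine C7a, and the axial C6–H on the face away from the C1 acyloxy group is removed with oxygen returned to that face, giving the axial (6S) alcohol.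

**Step 7**
Reactants: 13 (1R,3aR,4R,6S,7aS)-6-hydroxy-7-methylidene-2-oxo-4-(propan-2-yl)octahydro-1H-inden-1-yl (2R)-2-methylbutanoate; 14 (2E)-3-methylpent-2-enoic acid
Product: 15 (1R,3aR,4R,6S,7aS)-7-methylidene-1-{[(2R)-2-methylbutanoyl]oxy}-2-oxo-4-(propan-2-yl)octahydro-1H-inden-6-yl (2E)-3-methylpent-2-enoate
Conditions: 14 (1.5 equiv), DCC, DMAP (0.2 equiv), CH2Cl2, 0 → 23 °C
Reagents that add atoms: none
Why: Steglich esterification with retention at C6; carbodiimide activation avoids the ketene pathway that could scramble the trisubstituted enoate geometry.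

**Step 8**
Reactants: 15 (1R,3aR,4R,6S,7aS)-7-methylidene-1-{[(2R)-2-methylbutanoyl]oxy}-2-oxo-4-(propan-2-yl)octahydro-1H-inden-6-yl (2E)-3-methylpent-2-enoate
Product: 16 (1R,3R,3aR,4R,6S,7aS)-3-acetyl-7-methylidene-1-{[(2R)-2-methylbutanoyl]oxy}-2-oxo-4-(propan-2-yl)octahydro-1H-inden-6-yl (2E)-3-methylpent-2-enoate
Conditions: MgBr2·OEt2 (2.5 equiv), iPr2NEt, 1-acetylbenzotriazole, CH2Cl2, 23 °C
Reagents that add atoms: 1-acetyl-1H-benzotriazole CC(=O)n1nnc2ccccc21
Why: Soft-enolisation Claisen-type C-acylation: only acylation at the C3 methylene can be trapped as the stable magnesium β-diketonate (acylation at the fully substituted C1 is reversible, and O-to-C migration of the C1 ester would need a strained bridged intermediate); the labile C3 centre is expected to settle trans to the C3a–C4 bond.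

**Step 9**
Reactants: 16 (1R,3R,3aR,4R,6S,7aS)-3-acetyl-7-methylidene-1-{[(2R)-2-methylbutanoyl]oxy}-2-oxo-4-(propan-2-yl)octahydro-1H-inden-6-yl (2E)-3-methylpent-2-enoate
Product: 17 (1R,3R,3aR,4R,6S,7aS)-3-[(1S)-1-hydroxyethyl]-7-methylidene-1-{[(2R)-2-methylbutanoyl]oxy}-2-oxo-4-(propan-2-yl)octahydro-1H-inden-6-yl (2E)-3-methylpent-2-enoate
Conditions: RuCl(TsDPEN)(p-cymene) (2 mol%, one enantiomer), HCO2H/Et3N (5:2), CH2Cl2, 23 °C
Reagents that add atoms: none
Why: Noyori asymmetric transfer hydrogenation with dynamic kinetic resolution of a 2-alkyl-1,3-diketone: the unhindered methyl ketone is reduced before the doubly flanked ring ketone, the catalyst enantiomer is chosen to give the S carbinol, and the rapidly epimerising C3 is funnelled to the 3R product (side chain trans to C3a–C4, syn to the new hydroxyl).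

**Compound list**
1 | 3-methylbutanal | CC(C)CC=O | starting material
2 | but-3-en-2-one | C=CC(C)=O | starting material
3 | (2R)-5-oxo-2-(propan-2-yl)hexanal | CC(=O)CC[C@@H](C=O)C(C)C | intermediate (not isolated)
4 | (4R)-4-(propan-2-yl)cyclohex-2-en-1-one, (R)-cryptone | O=C1C=C[C@@H](C(C)C)CC1 | intermediate
5 | (1,3-dioxolan-2-ylmethyl)magnesium bromide | Br[Mg]CC1OCCO1 | starting material
6 | {[(3R,4R)-3-(1,3-dioxolan-2-ylmethyl)-4-(propan-2-yl)cyclohex-1-en-1-yl]oxy}trimethylsilane | C[Si](C)(C)OC1=C[C@H](CC2OCCO2)[C@@H](C(C)C)CC1 | intermediate (not isolated)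
7 | (2R,3R,4R)-2-(dimethoxymethyl)-3-(1,3-dioxolan-2-ylmethyl)-4-(propan-2-yl)cyclohexan-1-one | O=C1[C@@H](C(OC)OC)[C@H](CC2OCCO2)[C@@H](C(C)C)CC1 | intermediate
8 | 2-{[(1R,2S,6R)-2-(dimethoxymethyl)-3-methylidene-6-(propan-2-yl)cyclohexyl]methyl}-1,3-dioxolane | C=C1[C@@H](C(OC)OC)[C@H](CC2OCCO2)[C@@H](C(C)C)CC1 | intermediate
9 | (1S,2R,3R)-6-methylidene-2-(2-oxoethyl)-3-(propan-2-yl)cyclohexane-1-carbaldehyde | C=C1[C@@H](C=O)[C@H](CC=O)[C@@H](C(C)C)CC1 | intermediate (not isolated)
10 | (1S,3aR,4R,7aS)-1-hydroxy-7-methylidene-4-(propan-2-yl)octahydro-2H-inden-2-one | C=C1[C@@H]2[C@H](CC(=O)[C@H]2O)[C@@H](C(C)C)CC1 | intermediate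
11 | (2R)-2-methylbutanoic acid | CC[C@@H](C)C(=O)O | starting material
12 | (1R,3aR,4R,7aS)-7-methylidene-2-oxo-4-(propan-2-yl)octahydro-1H-inden-1-yl (2R)-2-methylbutanoate | C=C1[C@@H]2[C@H](CC(=O)[C@@H]2OC(=O)[C@H](C)CC)[C@@H](C(C)C)CC1 | intermediate
13 | (1R,3aR,4R,6S,7aS)-6-hydroxy-7-methylidene-2-oxo-4-(propan-2-yl)octahydro-1H-inden-1-yl (2R)-2-methylbutanoate | C=C1[C@@H]2[C@H](CC(=O)[C@@H]2OC(=O)[C@H](C)CC)[C@@H](C(C)C)C[C@@H]1O | intermediate
14 | (2E)-3-methylpent-2-enoic acid | CC/C(C)=C/C(=O)O | starting material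
15 | (1R,3aR,4R,6S,7aS)-7-methylidene-1-{[(2R)-2-methylbutanoyl]oxy}-2-oxo-4-(propan-2-yl)octahydro-1H-inden-6-yl (2E)-3-methylpent-2-enoate | C=C1[C@@H]2[C@H](CC(=O)[C@@H]2OC(=O)[C@H](C)CC)[C@@H](C(C)C)C[C@@H]1OC(=O)/C=C(\C)CC | intermediate
16 | (1R,3R,3aR,4R,6S,7aS)-3-acetyl-7-methylidene-1-{[(2R)-2-methylbutanoyl]oxy}-2-oxo-4-(propan-2-yl)octahydro-1H-inden-6-yl (2E)-3-methylpent-2-enoate | C=C1[C@@H]2[C@H]([C@H](C(C)=O)C(=O)[C@@H]2OC(=O)[C@H](C)CC)[C@@H](C(C)C)C[C@@H]1OC(=O)/C=C(\C)CC | intermediate
17 | (1R,3R,3aR,4R,6S,7aS)-3-[(1S)-1-hydroxyethyl]-7-methylidene-1-{[(2R)-2-methylbutanoyl]oxy}-2-oxo-4-(propan-2-yl)octahydro-1H-inden-6-yl (2E)-3-methylpent-2-enoate | C=C1[C@@H]2[C@H]([C@H]([C@H](C)O)C(=O)[C@@H]2OC(=O)[C@H](C)CC)[C@@H](C(C)C)C[C@@H]1OC(=O)/C=C(\C)CC | target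

**Totals**
Total steps: 9. Longest linear sequence: 9 steps (1 and 2 to 17).

**Steps most likely to fail**

Step 4. The β,γ-unsaturated aldehyde may slip into conjugation or epimerise under amine/carbene conditions, or the benzoin may be unselective at C1. The fallback keeps a reversed-polarity ring closure but makes it reductive and base-free. It sets out from 9 (made from 8 as in step 4). Treatment at once with SmI2 (2.2 equiv), t-BuOH, THF, −78 °C gives, by ketyl pinacol coupling through a samarium-chelated cis arrangement, (1S,2R,3aR,4R,7aS)-7-methylidene-4-(propan-2-yl)octahydro-1H-indene-1,2-diol F1. The less hindered C2 carbinol is then oxidised through the stannylene acetal (Bu2SnO, MeOH, reflux; then NBS, CHCl3, 23 °C), and the route is rejoined at 10.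

Step 5. Mitsunobu inversion of a hindered α-ketol may give elimination or retention. The fallback sets out from 10 and separates activation from displacement. Tf2O, pyridine, CH2Cl2, −78 °C gives (1S,3aR,4R,7aS)-7-methylidene-2-oxo-4-(propan-2-yl)octahydro-1H-inden-1-yl trifluoromethanesulfonate F2. This is displaced with inversion by the caesium salt of 11 (11, Cs2CO3, 18-crown-6, toluene, 0 °C), and the route is rejoined at 12.

Step 8. C-acetylation beside an α'-acyloxy ketone may give O-acylation, acyl scrambling or loss of the C1 configuration. The fallback sets out from 15 and replaces acylation by aldol addition followed by oxidation. Cy2BCl, Et3N, Et2O, −78 °C, then acetaldehyde (Paterson-type enolisation away from the acyloxy group) is expected to give mainly the anti aldol (1R,3R,3aR,4R,6S,7aS)-3-[(1R)-1-hydroxyethyl]-7-methylidene-1-{[(2R)-2-methylbutanoyl]oxy}-2-oxo-4-(propan-2-yl)octahydro-1H-inden-6-yl (2E)-3-methylpent-2-enoate F3. Its carbinol configuration does not matter, because Dess–Martin periodinane, CH2Cl2, 23 °C oxidises it to the diketone, and the route is rejoined at 16.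

**Further compounds**
F1 | step 4 | (1S,2R,3aR,4R,7aS)-7-methylidene-4-(propan-2-yl)octahydro-1H-indene-1,2-diol | C=C1[C@@H]2[C@H](C[C@@H](O)[C@H]2O)[C@@H](C(C)C)CC1
F2 | step 5 | (1S,3aR,4R,7aS)-7-methylidene-2-oxo-4-(propan-2-yl)octahydro-1H-inden-1-yl trifluoromethanesulfonate | C=C1[C@@H]2[C@H](CC(=O)[C@H]2OS(=O)(=O)C(F)(F)F)[C@@H](C(C)C)CC1
F3 | step 8 | (1R,3R,3aR,4R,6S,7aS)-3-[(1R)-1-hydroxyethyl]-7-methylidene-1-{[(2R)-2-methylbutanoyl]oxy}-2-oxo-4-(propan-2-yl)octahydro-1H-inden-6-yl (2E)-3-methylpent-2-enoate | C=C1[C@@H]2[C@H]([C@H]([C@@H](C)O)C(=O)[C@@H]2OC(=O)[C@H](C)CC)[C@@H](C(C)C)C[C@@H]1OC(=O)/C=C(\C)CC
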